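## Structural features

The target 34 is a C2-symmetric molecule built on a central tetrahydrofuran (O1, C2, C3, C4, C5). C2 and C5 each carry a 3-methoxy-4-oxyphenyl ring, C3 and C4 each carry a methyl group, and the para oxygen of each ring is bound to C8 of a 1-(3,4-dimethoxyphenyl)-1-hydroxypropan-2-yl chain (C7 carbinol, C8 ether carbon).

The ring holds four contiguous stereocentres, C2 (R), C3 (S), C4 (S), C5 (R). Each aryl group is cis to the neighbouring methyl group, the methyl groups are trans to each other, and the aryl groups are trans across O1 (cis,trans,cis).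

Each side chain holds two adjacent stereocentres, C7 (R) and C8 (R), in the threo relationship. The ring set and the side-chain sets are too far apart to control one another.

The fragile groups are the C2–O1 and C5–O1 bonds (benzylic ethers para to an oxygen donor, which ionise with acid or open through a quinone methide when the phenol is free), the electron-rich benzylic C7 alcohols, and C8–H in any intermediate that has a carbonyl group at C7.

The real difficulty is that the cis,trans,cis ring is not the thermodynamically preferred arrangement. It must be closed under stereospecific kinetic control and must not meet ionising conditions afterwards.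

The key step uses the O1–C2 bond. C2 is a secondary benzylic carbon that can act as an electrophile, so an open chain of opposite C2 configuration, (2S), closes by backside attack of the C5 oxygen. The para oxygen of each aryl ring is first the place where the benzylic reactivity is turned down (as a sulfonate) and later the anchor for the side chains.

## Logic of the disconnections

34 to 33. The two C7–H bonds of 34 are removed, which leads back to the two carbonyl groups of 33. The reason is that C7 can then be set by 1,2-induction from C8. The gain is two fewer stereocentres and an electrophile-activating carbonyl beside C8. The demand is hydride delivery in the non-chelated Felkin–Anh sense at both carbonyl groups, without base that would enolise toward C8.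

33 to 25 and 32. The two O–C8 bonds are cut. This is the symmetric, convergent cut, and C8 can come from the chiral pool with inversion. The gain is a small enantiopure electrophile, 32, and the core as 25. The demand is a clean twofold SN2 with inversion, so the leaving group must not be able to return as a nucleophile and the base must not epimerise 32 or 33.

32 to 31, 27, 29, 28 and 26. The O–S bond of 32 leads to 31. The C7–aryl bond of 31 is cut to 27 and 29 (from 28), and the amide bond of 27 leads to 26. C8 is bought ready-made in 26. The demand is that the α-oxygenated carbonyl compounds are never enolised.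

25 to 24. The two aryl O–S bonds are cut. They are present only because the ring closure needs electron-poor aryl rings. The demand is cleavage without acid and without hot base, so that C2 and C5 keep their configuration.

24 to 22 (through 23). The O1–C2 bond is cut. This turns the cis C2/C3 ring relationship into an anti relationship in an open chain, which is the one that ketone reduction supplies. The gain is that the ring problem becomes an acyclic one. The demand is pure backside displacement at C2 with no ionisation and no elimination.

22 to 21 to 20. The C2 O–S bond leads to 21, and the C2–H bond of 21 leads to the C2 carbonyl group of 20. The reason is substrate control from C3. The demand is Felkin–Anh selectivity in the reduction, then sulfonylation with retention and without a nucleophilic counter-ion.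

20 to 15 and 18 (17, 16). The C2–aryl bond is cut. Both aryl rings then come from the same type of phenol sulfonate. The demand is an arylmagnesium reagent that coexists with an aryl sulfonate and an acyl substitution that stops at the ketone without epimerising C3.

15 to 14 to 13. The O–Si bond and the amide C–N bond are traced back to the ring acyl C–O bond of 13. The reason is that a five-membered ring is the best template for the C3/C4 relationship. The demand is that the freed C5 hydroxyl is capped before it re-closes.

13 to 12 to 11. The C3–CH3 bond is cut. The C4 methyl group and the C5 aryl group sit on one face of the ring, so the electrophile has one open face. The demand is monoalkylation.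

11 to 10, 9, 8 and 7. The carbonyl oxidation level is taken down to the primary alcohol of 9, and its C–O bond is traced to the terminal alkene carbon of 7. The gain is that both oxygens of the ring come from simple operations. The demand is chemoselective oxidation at the primary carbon.

7 to 6, 5, 4, 3, 2 and 1. The C4–C5 bond is cut between the carbonyl carbon of 2 and the crotyl unit of 5 (from 3 through 4). Both C4 and C5 are set in one step, relative configuration from the alkene geometry and absolute configuration from the boron ligands. 2 comes from 1 by O–S bond formation.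

## Other disconnections considered

Alternative 1: The cut is at the two aryl carbon to oxygen bonds that join the core rings to the side-chain oxygens. The forward step would couple the core dibromide A2 twice with the preformed threo alcohol A3 under Pd2(dba)3, a di-tert-butyl biarylphosphine and base to give the bis(methoxymethyl ether) A1, followed by acidic deprotection to 34.
- In its favour: C8 never becomes an electrophile and is never α to a carbonyl group, so both side-chain stereocentres are fixed in A3 before they meet the core. On the security of C7 and C8 this alternative is the better plan. A2 could be made by the same invertive closure, since bromine is also electron-withdrawing, so on the core the two plans are equal.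
- Against it: reductive elimination of an aryl–oxygen bond from divalent palladium is slowest for electron-rich, ortho-substituted aryl groups, which is what A2 offers. The secondary alkoxide of A3 has a β-hydrogen, so β-hydride elimination back to zerovalent palladium would compete. The coupling must succeed twice, and A3 is branched next to the reacting oxygen. The final acid treatment meets a core whose benzylic ethers are electron-rich again.
- Comparison: the SN2 displacement on an α-keto sulfonate in the chosen plan is the more dependable bond formation. From the core to 34 this alternative needs two steps against three, which is better, but A3 needs more steps than 32, so the totals are about equal.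

Alternative 2: The cut removes C3–C4, O1–C2 and O1–C5 at once, so the ring falls into two identical halves and water. The forward step would oxidise the (E)-propenylarene A5 at a carbon anode in wet acetonitrile: the radical cations would couple at their β-carbons (C3–C4) and one water molecule would capture both benzylic cation centres, giving the bis(acetate) A4, then 34 after ester cleavage.
- In its favour: it uses the twofold symmetry completely and makes three bonds and four stereocentres in one operation. On step count and convergence it is clearly the better plan.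
- Against it: nothing in A5 controls the ring. The C–O bonds would form through the benzylic cations that the chosen plan is designed to avoid, so the aryl/methyl relationships should follow the preference for trans, and the cis,trans,cis ring would be expected as a minor component at best. Even that component would be two diastereomers, because the side-chain stereocentres are too remote to select one ring enantiomer. The dimethoxyphenyl ring of A5 is also oxidisable, and cyclobutane or aryltetralin dimers could compete.
- Comparison: on structural control it is the weaker plan; the stereochemical problem that defines the target would be left to chance.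

Alternative 3: The cut is at C2–C3, with the C3 methyl group carried as a formyl group. The forward step would treat the dihydrodioxepine A7 with BF3·OEt2. The acetal C–O bond would ionise to an oxocarbenium ion and a tethered enolate, which would recombine through carbon to the tetrahydrofuran-3-carbaldehyde A6. The formyl group would then be taken down to methyl, and hydrogenolysis would lead to 25.
- In its favour: a carbon–carbon bond and the ring are made in one step with two stereocentres, which is more skeletal gain than the key step of the chosen plan and is better on that point. C4 and C5 would come from the same crotylation chemistry, which is equal. The benzyl ethers leave by neutral hydrogenolysis, which is gentler than desulfonylation and better.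
- Against it: the ionisation puts the positive charge at C2 beside an electron-rich aryl ring, the opposite of the chosen design. The C2/C3 relationship would depend on an ion-pair recombination and on whether the Lewis acid later re-opens the ring at C2 or enolises the aldehyde at C3. The target needs the more hindered arrangement, with the C3 substituent cis to the C2 aryl group. Removing the formyl oxygen costs about three operations next to sensitive benzylic ethers.
- Comparison: the step count to 25 would be about equal or slightly better if every step worked. The mechanism is a stepwise cationic process against a stereospecific displacement, so the stereochemical outcome is less secure.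

Key step: step 11

Remark on the chemistry: the ring is numbered O1, C2 to C5 in all intermediates, C2 being the carbon that carries the leaving group in 22; 22 is (2S,3S,4S,5R) and 24 is (2R,3S,4S,5R), which differ only by inversion at C2, so both structures are used without correction.

Remark on the chemistry: a racemic α-haloketone cannot deliver the (8R) ether centres, so the enantiopure α-keto tosylate 32 is used; 22 is made with Ms2O so that no chloride is present that could displace the mesylate and lead to overall retention.

Assumption: the (Z)-crotylborane from (+)-Ipc2BOMe (from (−)-α-pinene) attacks the Re face of aryl aldehydes; should the opposite sense be found, the enantiomeric borane is used.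

## Route

Step 1
Reactants: 1 vanillin
Product: 2 4-formyl-2-methoxyphenyl 4-methylbenzenesulfonate
Conditions: TsCl, Et3N, 4-(dimethylamino)pyridine (cat.), CH2Cl2, 0 °C to rt
Reagents that add atoms: p-toluenesulfonyl chloride, Cc1ccc(S(=O)(=O)Cl)cc1
Why: O-sulfonylation of a phenol; the tosylate is the electron-withdrawing spectator group needed later at C5 and makes the aldehyde more electrophilic.

Step 2
Reactants: 2 4-formyl-2-methoxyphenyl 4-methylbenzenesulfonate; 3 (Z)-but-2-ene
Product: 7 2-methoxy-4-[(1R,2S)-1-hydroxy-2-methylbut-3-en-1-yl]phenyl 4-methylbenzenesulfonate, via (Z)-crotylpotassium 4 (not isolated), via (Z)-crotylborane 5 (not isolated), via borinate adduct 6 (not isolated)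
Conditions: 3, KOt-Bu, n-BuLi, THF, −78 to −45 °C; (+)-Ipc2BOMe, −78 °C; BF3·OEt2, −78 °C; 2, −78 °C; NaBO3·4H2O, H2O, rt
Reagents that add atoms: none
Why: Brown crotylboration through a chair Zimmerman–Traxler transition state; the (Z)-crotyl geometry gives the syn pair and the Ipc groups from (−)-α-pinene direct attack to the Re face of the aldehyde, setting future C5 (R) and C4 (S).

Step 3
Reactants: 7 2-methoxy-4-[(1R,2S)-1-hydroxy-2-methylbut-3-en-1-yl]phenyl 4-methylbenzenesulfonate
Product: 9 2-methoxy-4-[(1R,2S)-1,4-dihydroxy-2-methylbutyl]phenyl 4-methylbenzenesulfonate, via bis(boryl) adduct 8 (not isolated)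
Conditions: 9-BBN (2.5 equiv), THF, 0 °C to rt; NaBO3·4H2O, H2O, rt
Reagents that add atoms: sodium perborate (oxygen source), [Na+].[Na+].O[B-]1(O)OO[B-](O)(O)OO1
Why: anti-Markovnikov hydroboration–oxidation of the terminal alkene; perborate is used in place of alkaline peroxide to spare the aryl sulfonate, and no stereocentre is touched.

Step 4
Reactants: 9 2-methoxy-4-[(1R,2S)-1,4-dihydroxy-2-methylbutyl]phenyl 4-methylbenzenesulfonate
Product: 11 2-methoxy-4-[(2R,3S)-3-methyl-5-oxotetrahydrofuran-2-yl]phenyl 4-methylbenzenesulfonate, via lactol 10 (not isolated)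
Conditions: TEMPO [(2,2,6,6-tetramethylpiperidin-1-yl)oxyl] (cat.), PhI(OAc)2, CH2Cl2, rt
Reagents that add atoms: none
Why: oxoammonium-mediated oxidative lactonisation of a 1,4-diol; the primary alcohol is oxidised first, the hydroxy aldehyde closes to lactol 10, and this is oxidised to the lactone before the secondary benzylic alcohol can react.

Step 5
Reactants: 11 2-methoxy-4-[(2R,3S)-3-methyl-5-oxotetrahydrofuran-2-yl]phenyl 4-methylbenzenesulfonate
Product: 13 2-methoxy-4-[(2R,3S,4S)-3,4-dimethyl-5-oxotetrahydrofuran-2-yl]phenyl 4-methylbenzenesulfonate, via lithium enolate 12 (not isolated)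
Conditions: LiN(SiMe3)2, THF, −78 °C; MeI, −78 to −40 °C
Reagents that add atoms: iodomethane, CI
Why: lactone enolate alkylation; the C4 methyl and C5 aryl groups shield one face, so iodomethane enters trans to the C4 methyl group and sets future C3 (S).

Step 6
Reactants: 13 2-methoxy-4-[(2R,3S,4S)-3,4-dimethyl-5-oxotetrahydrofuran-2-yl]phenyl 4-methylbenzenesulfonate
Product: 15 (2S,3S,4R)-N-methoxy-N,2,3-trimethyl-4-[3-methoxy-4-(tosyloxy)phenyl]-4-(triethylsilyloxy)butanamide, via hydroxy Weinreb amide 14 (not isolated)
Conditions: Me(MeO)NH·HCl, AlMe3, CH2Cl2, 0 °C to rt; aq. potassium sodium tartrate (KNaC4H4O6); crude 14: Et3SiOTf, 2,6-lutidine, CH2Cl2, −78 to 0 °C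
Reagents that add atoms: N,O-dimethylhydroxylamine hydrochloride, CNOC.Cl; triethylsilyl trifluoromethanesulfonate, CC[Si](CC)(CC)OS(=O)(=O)C(F)(F)F
Why: Weinreb aminolysis of the lactone by the aluminium amide, which is not basic enough to enolise C3; fast silylation of the crude C5 alcohol prevents relactonisation.

Step 7
Reactants: 16 4-bromo-2-methoxyphenol
Product: 17 4-bromo-2-methoxyphenyl 4-methylbenzenesulfonate
Conditions: TsCl, Et3N, 4-(dimethylamino)pyridine (cat.), CH2Cl2, 0 °C to rt
Reagents that add atoms: p-toluenesulfonyl chloride, Cc1ccc(S(=O)(=O)Cl)cc1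
Why: O-sulfonylation of a phenol; it installs the deactivating group for the C2 aryl ring before the organometallic step.

Step 8
Reactants: 15 (2S,3S,4R)-N-methoxy-N,2,3-trimethyl-4-[3-methoxy-4-(tosyloxy)phenyl]-4-(triethylsilyloxy)butanamide; 17 4-bromo-2-methoxyphenyl 4-methylbenzenesulfonate
Product: 20 (2S,3S,4R)-2,3-dimethyl-1,4-bis[3-methoxy-4-(tosyloxy)phenyl]-4-(triethylsilyloxy)butan-1-one, via arylmagnesium chloride 18 (not isolated), via tetrahedral adduct 19 (not isolated)
Conditions: 17, iPrMgCl·LiCl, THF, 0 °C to rt; then 15, THF, −20 to 0 °C; aq. NH4Cl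
Reagents that add atoms: none
Why: bromine–magnesium exchange para to a sulfonate gives a stable arylmagnesium reagent; Weinreb ketone synthesis stops at the chelated adduct 19, so there is no over-addition and C3 is not enolised at low temperature.

Step 9
Reactants: 20 (2S,3S,4R)-2,3-dimethyl-1,4-bis[3-methoxy-4-(tosyloxy)phenyl]-4-(triethylsilyloxy)butan-1-one
Product: 21 (1S,2S,3S,4R)-2,3-dimethyl-1,4-bis[3-methoxy-4-(tosyloxy)phenyl]-4-(triethylsilyloxy)butan-1-ol
Conditions: LiBH(s-Bu)3, THF, −78 °C; NaBO3·4H2O, H2O, 0 °C to rt
Reagents that add atoms: none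
Why: Felkin–Anh-controlled hydride reduction; the branched chain on C3 stands anti to the incoming bulky hydride, which passes the C3 hydrogen and gives the anti C2/C3 carbinol, C2 (S).

Step 10
Reactants: 21 (1S,2S,3S,4R)-2,3-dimethyl-1,4-bis[3-methoxy-4-(tosyloxy)phenyl]-4-(triethylsilyloxy)butan-1-ol
Product: 22 (1S,2S,3S,4R)-2,3-dimethyl-1,4-bis[3-methoxy-4-(tosyloxy)phenyl]-4-(triethylsilyloxy)butyl methanesulfonate
Conditions: Ms2O, Et3N, 4-(dimethylamino)pyridine (cat.), CH2Cl2, −20 to 0 °C; used without chromatography
Reagents that add atoms: methanesulfonic anhydride, CS(=O)(=O)OS(C)(=O)=O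
Why: O-mesylation with retention at C2, since only the O–H bond is broken; the anhydride avoids chloride, and the electron-poor aryl ring keeps the benzylic mesylate from ionising.

Step 11
Reactants: 22 (1S,2S,3S,4R)-2,3-dimethyl-1,4-bis[3-methoxy-4-(tosyloxy)phenyl]-4-(triethylsilyloxy)butyl methanesulfonate
Product: 24 (2R,3S,4S,5R)-2,5-bis[3-methoxy-4-(tosyloxy)phenyl]-3,4-dimethyltetrahydrofuran, via C5 alkoxide 23 (not isolated)
Conditions: Bu4NF (1.0 M in THF), THF, 0 °C to rt
Reagents that add atoms: none
Why: Fluoride attacks silicon of the triethylsilyl ether and releases the C5 alkoxide 23 as its tetrabutylammonium salt. The alkoxide then attacks C2 from the face opposite the mesylate, the closest known reaction type being the intramolecular Williamson etherification of a 1,4-diol monosulfonate. The one ring that forms, the tetrahydrofuran, closes in the 5-exo-tet mode, which allows the collinear arrangement of nucleophile, C2 and leaving group. The one new ring stereocentre, C2, is controlled by the (2S) configuration of the mesylate from steps 9 and 10: inversion turns the anti C2/C3 pair into the cis aryl/methyl pair, C2 (R). C5 keeps its configuration because its C–O bond is not broken, and C3 and C4 are not touched. The step needs substitution with inversion to win over ionisation at C2, which would give the trans epimer, and over elimination toward C3. The para sulfonyloxy group on each aryl ring destabilises the benzylic cation, and the high effective molarity of the internal alkoxide, the non-ionising solvent and the low temperature favour the concerted displacement. The aryl tosylates should survive fluoride at this temperature.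

Step 12
Reactants: 24 (2R,3S,4S,5R)-2,5-bis[3-methoxy-4-(tosyloxy)phenyl]-3,4-dimethyltetrahydrofuran
Product: 25 4,4′-[(2R,3S,4S,5R)-3,4-dimethyltetrahydrofuran-2,5-diyl]bis(2-methoxyphenol)
Conditions: Mg turnings, MeOH/THF, rt; aq. NH4Cl
Reagents that add atoms: none
Why: reductive desulfonylation by electron transfer from magnesium in methanol cleaves the aryl S–O bonds at room temperature; without acid or hot hydroxide, C2 and C5 should not open through a cation or a quinone methide.

Step 13
Reactants: 26 ethyl (S)-lactate
Product: 27 (S)-2-hydroxy-N-methoxy-N-methylpropanamide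
Conditions: Me(MeO)NH·HCl, iPrMgCl, THF, −20 to 0 °C; aq. NH4Cl
Reagents that add atoms: N,O-dimethylhydroxylamine hydrochloride, CNOC.Cl
Why: Weinreb amide formation by ester aminolysis with the magnesium amide; the stereocentre carries an alkoxide under these conditions and is not enolised.

Step 14
Reactants: 27 (S)-2-hydroxy-N-methoxy-N-methylpropanamide; 28 4-bromo-1,2-dimethoxybenzene
Product: 31 (S)-1-(3,4-dimethoxyphenyl)-2-hydroxypropan-1-one, via arylmagnesium bromide 29 (not isolated), via tetrahedral adduct 30 (not isolated)
Conditions: 28, Mg turnings, THF, rt to 40 °C; 27, iPrMgCl (1 equiv), THF, −20 °C; then 29, 0 °C to rt; aq. NH4Cl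
Reagents that add atoms: none
Why: Grignard formation and Weinreb ketone synthesis on the magnesium alkoxide of 27; the chelated adduct 30 releases the ketone only on work-up, which protects the (S) centre from enolisation.

Step 15
Reactants: 31 (S)-1-(3,4-dimethoxyphenyl)-2-hydroxypropan-1-one
Product: 32 (S)-1-(3,4-dimethoxyphenyl)-1-oxopropan-2-yl 4-methylbenzenesulfonate
Conditions: TsCl, Et3N, 4-(dimethylamino)pyridine (cat.), CH2Cl2, 0 °C
Reagents that add atoms: p-toluenesulfonyl chloride, Cc1ccc(S(=O)(=O)Cl)cc1
Why: O-sulfonylation with retention; unlike a halide, the departing tosylate cannot return as a nucleophile and racemise the electrophile.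

Step 16
Reactants: 25 4,4′-[(2R,3S,4S,5R)-3,4-dimethyltetrahydrofuran-2,5-diyl]bis(2-methoxyphenol); 32 (S)-1-(3,4-dimethoxyphenyl)-1-oxopropan-2-yl 4-methylbenzenesulfonate
Product: 33 (2R,2′R)-2,2′-{[(2R,3S,4S,5R)-3,4-dimethyltetrahydrofuran-2,5-diyl]bis[(2-methoxy-4,1-phenylene)oxy]}bis[1-(3,4-dimethoxyphenyl)propan-1-one]
Conditions: 32 (2.4 equiv), BEMP (2-tert-butylimino-2-diethylamino-1,3-dimethylperhydro-1,3,2-diazaphosphorine, 2.1 equiv), CH2Cl2, 0 °C to rt
Reagents that add atoms: none
Why: twofold Williamson-type SN2 etherification; each phenoxide displaces the α-keto tosylate with inversion, (S) to (R) at C8, the carbonyl group accelerating the displacement, and the non-ionic phosphazene base is used in no excess over the phenol so that C8 is not enolised.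

Step 17
Reactants: 33 (2R,2′R)-2,2′-{[(2R,3S,4S,5R)-3,4-dimethyltetrahydrofuran-2,5-diyl]bis[(2-methoxy-4,1-phenylene)oxy]}bis[1-(3,4-dimethoxyphenyl)propan-1-one]
Product: 34 (1R,1′R,2R,2′R)-2,2′-{[(2R,3S,4S,5R)-3,4-dimethyltetrahydrofuran-2,5-diyl]bis[(2-methoxy-4,1-phenylene)oxy]}bis[1-(3,4-dimethoxyphenyl)propan-1-ol]
Conditions: polystyrene-bound quaternary ammonium borohydride (resin–NMe3+ BH4−), MeOH/CH2Cl2, 0 °C to rt
Reagents that add atoms: none
Why: Felkin–Anh (polar) reduction without a chelating cation; the C8–OAr bond stands anti to the incoming hydride, which should give the syn (threo) 7R,8R carbinol at both ketones, and the reagent is not basic enough to epimerise C8.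

## Compound list

1 | vanillin (4-hydroxy-3-methoxybenzaldehyde) | COc1cc(C=O)ccc1O | starting material
2 | 4-formyl-2-methoxyphenyl 4-methylbenzenesulfonate | COc1cc(C=O)ccc1OS(=O)(=O)c1ccc(C)cc1 | intermediate
3 | (Z)-but-2-ene | C/C=C\C | starting material
4 | (Z)-crotylpotassium | C/C=C\C[K] | intermediate
5 | (Z)-but-2-en-1-ylbis(isopinocampheyl)borane, Ipc groups from (−)-α-pinene | C/C=C\CB([C@H]1C[C@H]2C[C@@H]([C@@H]1C)C2(C)C)[C@H]1C[C@H]2C[C@@H]([C@@H]1C)C2(C)C | intermediate
6 | O-bis(isopinocampheyl)boryl derivative (borinate) of 7 | COc1cc([C@H](OB([C@H]2C[C@H]3C[C@@H]([C@@H]2C)C3(C)C)[C@H]2C[C@H]3C[C@@H]([C@@H]2C)C3(C)C)[C@@H](C)C=C)ccc1OS(=O)(=O)c1ccc(C)cc1 | intermediate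
7 | 2-methoxy-4-[(1R,2S)-1-hydroxy-2-methylbut-3-en-1-yl]phenyl 4-methylbenzenesulfonate | COc1cc([C@H](O)[C@@H](C)C=C)ccc1OS(=O)(=O)c1ccc(C)cc1 | intermediate
8 | O,C-bis(9-borabicyclo[3.3.1]nonan-9-yl) adduct of 7 (boron on the terminal carbon and on the carbinol oxygen) | COc1cc([C@H](OB2C3CCCC2CCC3)[C@@H](C)CCB2C3CCCC2CCC3)ccc1OS(=O)(=O)c1ccc(C)cc1 | intermediate
9 | 2-methoxy-4-[(1R,2S)-1,4-dihydroxy-2-methylbutyl]phenyl 4-methylbenzenesulfonate | COc1cc([C@H](O)[C@@H](C)CCO)ccc1OS(=O)(=O)c1ccc(C)cc1 | intermediate
10 | 4-[(2R,3S)-5-hydroxy-3-methyltetrahydrofuran-2-yl]-2-methoxyphenyl 4-methylbenzenesulfonate (lactol, either anomer) | COc1cc([C@@H]2OC(O)C[C@@H]2C)ccc1OS(=O)(=O)c1ccc(C)cc1 | intermediate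
11 | 2-methoxy-4-[(2R,3S)-3-methyl-5-oxotetrahydrofuran-2-yl]phenyl 4-methylbenzenesulfonate | COc1cc([C@@H]2OC(=O)C[C@@H]2C)ccc1OS(=O)(=O)c1ccc(C)cc1 | intermediate
12 | lithium enolate of 11 | COc1cc([C@@H]2OC(O[Li])=C[C@@H]2C)ccc1OS(=O)(=O)c1ccc(C)cc1 | intermediate
13 | 2-methoxy-4-[(2R,3S,4S)-3,4-dimethyl-5-oxotetrahydrofuran-2-yl]phenyl 4-methylbenzenesulfonate | COc1cc([C@@H]2OC(=O)[C@@H](C)[C@@H]2C)ccc1OS(=O)(=O)c1ccc(C)cc1 | intermediate
14 | (2S,3S,4R)-4-hydroxy-N-methoxy-N,2,3-trimethyl-4-[3-methoxy-4-(tosyloxy)phenyl]butanamide | CON(C)C(=O)[C@@H](C)[C@H](C)[C@@H](O)c1ccc(OS(=O)(=O)c2ccc(C)cc2)c(OC)c1 | intermediate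
15 | (2S,3S,4R)-N-methoxy-N,2,3-trimethyl-4-[3-methoxy-4-(tosyloxy)phenyl]-4-(triethylsilyloxy)butanamide | CON(C)C(=O)[C@@H](C)[C@H](C)[C@@H](O[Si](CC)(CC)CC)c1ccc(OS(=O)(=O)c2ccc(C)cc2)c(OC)c1 | intermediate
16 | 4-bromo-2-methoxyphenol | COc1cc(Br)ccc1O | starting material
17 | 4-bromo-2-methoxyphenyl 4-methylbenzenesulfonate | COc1cc(Br)ccc1OS(=O)(=O)c1ccc(C)cc1 | intermediate
18 | [3-methoxy-4-(tosyloxy)phenyl]magnesium chloride (LiCl complex) | COc1cc([Mg]Cl)ccc1OS(=O)(=O)c1ccc(C)cc1 | intermediate
19 | chloromagnesium salt of the tetrahedral adduct of 18 with 15 (carbinolamine carbon of either configuration) | COc1cc([C@H](O[Si](CC)(CC)CC)[C@@H](C)[C@H](C)C(O[Mg]Cl)(N(C)OC)c2ccc(OS(=O)(=O)c3ccc(C)cc3)c(OC)c2)ccc1OS(=O)(=O)c1ccc(C)cc1 | intermediate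
20 | (2S,3S,4R)-2,3-dimethyl-1,4-bis[3-methoxy-4-(tosyloxy)phenyl]-4-(triethylsilyloxy)butan-1-one | COc1cc([C@H](O[Si](CC)(CC)CC)[C@@H](C)[C@H](C)C(=O)c2ccc(OS(=O)(=O)c3ccc(C)cc3)c(OC)c2)ccc1OS(=O)(=O)c1ccc(C)cc1 | intermediate
21 | (1S,2S,3S,4R)-2,3-dimethyl-1,4-bis[3-methoxy-4-(tosyloxy)phenyl]-4-(triethylsilyloxy)butan-1-ol | COc1cc([C@H](O[Si](CC)(CC)CC)[C@@H](C)[C@H](C)[C@H](O)c2ccc(OS(=O)(=O)c3ccc(C)cc3)c(OC)c2)ccc1OS(=O)(=O)c1ccc(C)cc1 | intermediate
22 | (1S,2S,3S,4R)-2,3-dimethyl-1,4-bis[3-methoxy-4-(tosyloxy)phenyl]-4-(triethylsilyloxy)butyl methanesulfonate; ring numbering (2S,3S,4S,5R) | COc1cc([C@H](O[Si](CC)(CC)CC)[C@@H](C)[C@H](C)[C@H](OS(C)(=O)=O)c2ccc(OS(=O)(=O)c3ccc(C)cc3)c(OC)c2)ccc1OS(=O)(=O)c1ccc(C)cc1 | intermediate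
23 | tetrabutylammonium C5 alkoxide of the desilylated mesylate | COc1cc([C@H]([O-])[C@@H](C)[C@H](C)[C@H](OS(C)(=O)=O)c2ccc(OS(=O)(=O)c3ccc(C)cc3)c(OC)c2)ccc1OS(=O)(=O)c1ccc(C)cc1.CCCC[N+](CCCC)(CCCC)CCCC | intermediate
24 | (2R,3S,4S,5R)-2,5-bis[3-methoxy-4-(tosyloxy)phenyl]-3,4-dimethyltetrahydrofuran | COc1cc([C@@H]2O[C@@H](c3ccc(OS(=O)(=O)c4ccc(C)cc4)c(OC)c3)[C@@H](C)[C@@H]2C)ccc1OS(=O)(=O)c1ccc(C)cc1 | intermediate
25 | 4,4′-[(2R,3S,4S,5R)-3,4-dimethyltetrahydrofuran-2,5-diyl]bis(2-methoxyphenol) | COc1cc([C@@H]2O[C@@H](c3ccc(O)c(OC)c3)[C@@H](C)[C@@H]2C)ccc1O | intermediate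
26 | ethyl (S)-lactate | C[C@H](O)C(=O)OCC | starting material
27 | (S)-2-hydroxy-N-methoxy-N-methylpropanamide | C[C@H](O)C(=O)N(C)OC | intermediate
28 | 4-bromo-1,2-dimethoxybenzene | COc1ccc(Br)cc1OC | starting material
29 | (3,4-dimethoxyphenyl)magnesium bromide | COc1ccc([Mg]Br)cc1OC | intermediate
30 | bis(halomagnesium) salt of the tetrahedral adduct of 29 with 27 | C[C@H](O[Mg]Cl)C(O[Mg]Br)(N(C)OC)c1ccc(OC)c(OC)c1 | intermediate
31 | (S)-1-(3,4-dimethoxyphenyl)-2-hydroxypropan-1-one | C[C@H](O)C(=O)c1ccc(OC)c(OC)c1 | intermediate
32 | (S)-1-(3,4-dimethoxyphenyl)-1-oxopropan-2-yl 4-methylbenzenesulfonate | C[C@H](OS(=O)(=O)c1ccc(C)cc1)C(=O)c1ccc(OC)c(OC)c1 | intermediate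
33 | (2R,2′R)-2,2′-{[(2R,3S,4S,5R)-3,4-dimethyltetrahydrofuran-2,5-diyl]bis[(2-methoxy-4,1-phenylene)oxy]}bis[1-(3,4-dimethoxyphenyl)propan-1-one] | COc1ccc(C(=O)[C@@H](C)Oc2ccc([C@@H]3O[C@@H](c4ccc(O[C@H](C)C(=O)c5ccc(OC)c(OC)c5)c(OC)c4)[C@@H](C)[C@@H]3C)cc2OC)cc1OC | intermediate
34 | (1R,1′R,2R,2′R)-2,2′-{[(2R,3S,4S,5R)-3,4-dimethyltetrahydrofuran-2,5-diyl]bis[(2-methoxy-4,1-phenylene)oxy]}bis[1-(3,4-dimethoxyphenyl)propan-1-ol] | COc1ccc([C@@H](O)[C@@H](C)Oc2ccc([C@@H]3O[C@@H](c4ccc(O[C@H](C)[C@H](O)c5ccc(OC)c(OC)c5)c(OC)c4)[C@@H](C)[C@@H]3C)cc2OC)cc1OC | target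

## Step count and least certain steps

Total step count: 17. Longest linear sequence: 13 steps (steps 1 to 6, 8 to 12, 16 and 17); steps 7 and 13 to 15 are side branches.

Step 11 (key step). The most likely failure is ionisation of the C2–O bond before the alkoxide arrives, which would erode the inversion and let the trans C2 epimer form. Base-induced elimination toward C3, or fluoride-induced loss of an aryl sulfonate followed by quinone methide formation, would have the same effect.

Step 17. The most likely failure is poor facial selectivity at one of the two carbonyl groups, for example through partial chelation by the aryl ether and methoxy oxygens; both reductions must follow the same sense. The fallback replaces substrate control by catalyst control. It sets out from 33 and uses a Corey–Bakshi–Shibata reduction with BH3·SMe2 and the enantiomer of 2-methyl-CBS-oxazaborolidine (1-methyl-3,3-diphenyltetrahydro-1H,3H-pyrrolo[1,2-c][1,3,2]oxazaborole) that is matched with the Felkin–Anh sense, expected to be the (R)-catalyst if the aryl group acts as the larger substituent. It comes back at 34. Compounds new to the list: none F0.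

Step 16. The most likely failure is enolisation under base, which would racemise 32 or epimerise C8 of 33, together with incomplete second alkylation. The fallback builds the ether before the ketone exists. It sets out from 25: Mitsunobu etherification with 26 (PPh3, DIAD, THF; inversion at the lactate carbon) should give the bis[(R)-2-aryloxypropanoate] F1. Aminolysis with Me(MeO)NH·HCl and iPrMgCl should give the bis(Weinreb amide) F2, and addition of 29 should give 33, where the route is rejoined.

Step 9. The most likely failure is insufficient facial selectivity, since the bias comes from C3 alone, which would leave a mixture of C2 epimers and later a mixture of ring isomers. The fallback sets out from 20 and uses catalyst-controlled Corey–Bakshi–Shibata reduction (BH3·SMe2 and the 2-methyl-CBS-oxazaborolidine enantiomer matched with the Felkin–Anh sense). It comes back at 21. Compounds new to the list: none F0.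

Step 8. The most likely failures are slow bromine–magnesium exchange, attack of the organomagnesium reagent at sulfonyl sulfur, or base-induced epimerisation at C3 during acyl substitution on the hindered amide. The fallback uses a more reactive electrophile. It sets out from 15: reduction with iBu2AlH in CH2Cl2 at −78 °C should give the aldehyde F3, addition of 18 at −78 °C should give the carbinol mixture F4 (both C2 epimers, of no consequence), and Dess–Martin oxidation should give 20, where the route is rejoined.

Further compounds

F0 | step 17 | none | none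
F1 | step 16 | diethyl (2R,2′R)-2,2′-{[(2R,3S,4S,5R)-3,4-dimethyltetrahydrofuran-2,5-diyl]bis[(2-methoxy-4,1-phenylene)oxy]}dipropanoate | CCOC(=O)[C@@H](C)Oc1ccc([C@@H]2O[C@@H](c3ccc(O[C@H](C)C(=O)OCC)c(OC)c3)[C@@H](C)[C@@H]2C)cc1OC
F2 | step 16 | (2R,2′R)-2,2′-{[(2R,3S,4S,5R)-3,4-dimethyltetrahydrofuran-2,5-diyl]bis[(2-methoxy-4,1-phenylene)oxy]}bis(N-methoxy-N-methylpropanamide) | CON(C)C(=O)[C@@H](C)Oc1ccc([C@@H]2O[C@@H](c3ccc(O[C@H](C)C(=O)N(C)OC)c(OC)c3)[C@@H](C)[C@@H]2C)cc1OC
F0 | step 9 | none | none
F3 | step 8 | (2S,3S,4R)-2,3-dimethyl-4-[3-methoxy-4-(tosyloxy)phenyl]-4-(triethylsilyloxy)butanal | O=C[C@@H](C)[C@H](C)[C@@H](O[Si](CC)(CC)CC)c1ccc(OS(=O)(=O)c2ccc(C)cc2)c(OC)c1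
F4 | step 8 | (2S,3S,4R)-2,3-dimethyl-1,4-bis[3-methoxy-4-(tosyloxy)phenyl]-4-(triethylsilyloxy)butan-1-ol, both C1 epimers | COc1cc([C@H](O[Si](CC)(CC)CC)[C@@H](C)[C@H](C)C(O)c2ccc(OS(=O)(=O)c3ccc(C)cc3)c(OC)c2)ccc1OS(=O)(=O)c1ccc(C)cc1
A1 | alternative 1 | bis(methoxymethyl ether) of 34 | COc1ccc([C@@H](OCOC)[C@@H](C)Oc2ccc([C@@H]3O[C@@H](c4ccc(O[C@H](C)[C@H](OCOC)c5ccc(OC)c(OC)c5)c(OC)c4)[C@@H](C)[C@@H]3C)cc2OC)cc1OC
A2 | alternative 1 | (2R,3S,4S,5R)-2,5-bis(4-bromo-3-methoxyphenyl)-3,4-dimethyltetrahydrofuran | COc1cc([C@@H]2O[C@@H](c3ccc(Br)c(OC)c3)[C@@H](C)[C@@H]2C)ccc1Br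
A3 | alternative 1 | (1R,2R)-1-(3,4-dimethoxyphenyl)-1-(methoxymethoxy)propan-2-ol | COc1ccc([C@@H](OCOC)[C@@H](C)O)cc1OC
A4 | alternative 2 | bis(acetate) of 34 | COc1ccc([C@@H](OC(C)=O)[C@@H](C)Oc2ccc([C@@H]3O[C@@H](c4ccc(O[C@H](C)[C@H](OC(C)=O)c5ccc(OC)c(OC)c5)c(OC)c4)[C@@H](C)[C@@H]3C)cc2OC)cc1OC
A5 | alternative 2 | (1R,2R)-1-(3,4-dimethoxyphenyl)-2-{2-methoxy-4-[(E)-prop-1-en-1-yl]phenoxy}propyl acetate | COc1ccc([C@@H](OC(C)=O)[C@@H](C)Oc2ccc(/C=C/C)cc2OC)cc1OC
A6 | alternative 3 | (2R,3S,4S,5R)-2,5-bis[4-(benzyloxy)-3-methoxyphenyl]-4-methyltetrahydrofuran-3-carbaldehyde | COc1cc([C@@H]2O[C@@H](c3ccc(OCc4ccccc4)c(OC)c3)[C@@H](C)[C@@H]2C=O)ccc1OCc1ccccc1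
A7 | alternative 3 | (4R,5S)-2,4-bis[4-(benzyloxy)-3-methoxyphenyl]-5-methyl-4,5-dihydro-1,3-dioxepine (acetal carbon of either configuration) | COc1cc(C2OC=C[C@H](C)[C@H](c3ccc(OCc4ccccc4)c(OC)c3)O2)ccc1OCc1ccccc1
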